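**Plan**
1. Retrosynthetic cuts: the C3–O ester bond; C11–O together with the C6=C7 shift (ene oxygenation of an isopropylidene ketone); C2–C3 of ring A; then C7–C11, C10–C1, C9=C10, C5–C10 and C4=C5.
2. Cutting C2–C3 leaves a 2,3-seco-eudesmane (elemane-type) ring B ketone with a vinyl group (C1=C2) on C10 and a C4(Me)(OSiEt3)–C3HO arm on C5; intramolecular alkene hydroacylation joins C2 to C3 again.
3. Enabling feature: the vinyl group sits on quaternary C10 and the formyl group on fully substituted C4, the two arms are trans-diequatorial on ring B and 1,6-related, so neither partner can isomerise or enolise and the exo alternative would be a strained trans-fused five-membered ketone.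
4. Forward order: C3–C9 chain (Wittig) → epoxide → isopropenyl opening → ring B by metathesis → enone → quaternary C10 → isopropylidene ketone → ring A → C3 alcohol → C11 oxygenation → ester.
5. Stereochemistry: C4 and C5 from the asymmetric epoxidation and its anti opening; C10 from conjugate addition anti to the C5 side chain; C3 from axial hydride addition; the (Z)-ester geometry comes with angelic acid.

Key step: step 12

Remark: eudesmane numbering is used (ring A = C1–C5 and C10, ring B = C5–C10, C14 on C10, C15 on C4, C11–C13 on C7); the target is taken as the (3S,4S,5R,10R) isomer with a (Z)-2-methylbut-2-enoyl ester, and 16 is carried as a mixture of epimers at its ring C2 because that centre becomes sp2 in step 10.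

Step 1
Reactants: 1 hex-5-enal; 2 ethyl 2-(triphenyl-λ5-phosphanylidene)propanoate
Product: 3 ethyl (2E)-2-methylocta-2,7-dienoate
Conditions: CH2Cl2, 25–40 °C
Reagents that add atoms: none
Why: Wittig olefination with a stabilised α-methyl ylide is expected to give the (E)-trisubstituted enoate (future C4=C5 bearing C15) and leaves the terminal alkene (future C9) untouched.

Step 2
Reactants: 3 ethyl (2E)-2-methylocta-2,7-dienoate
Product: 4 (2E)-2-methylocta-2,7-dien-1-ol
Conditions: iBu2AlH (2.2 equiv), CH2Cl2, −78 → 0 °C; aq. potassium sodium tartrate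
Reagents that add atoms: none
Why: 1,2-reduction of the conjugated ester with the aluminium hydride gives the allylic alcohol that the next step needs as its directing group.

Step 3
Reactants: 4 (2E)-2-methylocta-2,7-dien-1-ol
Product: 5 [(2R,3R)-2-methyl-3-(pent-4-en-1-yl)oxiran-2-yl]methanol
Conditions: Ti(OiPr)4 (10 mol%), D-(−)-diethyl tartrate (12 mol%), t-BuOOH, 4 Å molecular sieves, CH2Cl2, −20 °C
Reagents that add atoms: tert-butyl hydroperoxide, CC(C)(C)OO
Why: Katsuki–Sharpless asymmetric epoxidation of an (E)-2-methylalk-2-en-1-ol with the D-(−)-tartrate ligand should deliver oxygen to the face that gives the (2R,3R)-epoxide and so sets the C4 carbinol centre of the target, while the isolated terminal alkene lacks the directing hydroxyl and is not touched.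

Step 4
Reactants: 5 [(2R,3R)-2-methyl-3-(pent-4-en-1-yl)oxiran-2-yl]methanol; 6 prop-1-en-2-ylmagnesium bromide
Product: 7 (2S,3R)-2-methyl-3-(prop-1-en-2-yl)oct-7-ene-1,2-diol
Conditions: 6 (3 equiv), CuI (10 mol%), THF, −30 → 0 °C; aq. NH4Cl
Reagents that add atoms: none
Why: copper-catalysed SN2 opening of the 2,3-epoxy alcohol should take place at the secondary carbon (the quaternary one is blocked) with inversion, which sets C5 anti to the C4 oxygen and brings in C10 and C14 as the isopropenyl group.

Step 5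
Reactants: 7 (2S,3R)-2-methyl-3-(prop-1-en-2-yl)oct-7-ene-1,2-diol
Product: 8 (2S,3R)-2-methyl-3-(prop-1-en-2-yl)-1,2-bis(triethylsilyloxy)oct-7-ene
Conditions: Et3SiOTf (2.5 equiv), 2,6-lutidine, CH2Cl2, −78 → 0 °C
Reagents that add atoms: triethylsilyl trifluoromethanesulfonate, CC[Si](CC)(CC)OS(=O)(=O)C(F)(F)F
Why: the silyl triflate silylates the primary and the hindered tertiary hydroxyl alike, giving a pair of ethers of which the primary one can later be oxidised directly.

Step 6
Reactants: 8 (2S,3R)-2-methyl-3-(prop-1-en-2-yl)-1,2-bis(triethylsilyloxy)oct-7-ene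
Product: 9 (2S)-2-[(1R)-2-methylcyclohex-2-en-1-yl]-1,2-bis(triethylsilyloxy)propane
Conditions: second-generation Grubbs catalyst RuCl2(=CHPh)(PCy3)(H2IMes) (3 mol%), CH2Cl2, 40 °C
Reagents that add atoms: none
Why: ring-closing metathesis between the terminal alkene and the 1,1-disubstituted alkene should close ring B as the trisubstituted cyclohexene (C9=C10) with loss of ethene, six-ring formation being the only productive pathway.

Step 7
Reactants: 9 (2S)-2-[(1R)-2-methylcyclohex-2-en-1-yl]-1,2-bis(triethylsilyloxy)propane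
Product: 10 (4R)-4-[(2S)-1,2-bis(triethylsilyloxy)propan-2-yl]-3-methylcyclohex-2-en-1-one
Conditions: Rh2(cap)4 (cap = caprolactamate, 1 mol%), t-BuOOH (70% aq.), K2CO3, CH2Cl2, 25 °C
Reagents that add atoms: tert-butyl hydroperoxide, CC(C)(C)OO
Why: allylic oxidation by tert-butylperoxyl radicals generated on the dirhodium catalyst should abstract hydrogen from the unhindered ring methylene C8 and give the conjugated enone, since the tertiary allylic C5–H is shielded by the adjacent quaternary side chain and the methyl C–H bonds are stronger.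

Step 8
Reactants: 10 (4R)-4-[(2S)-1,2-bis(triethylsilyloxy)propan-2-yl]-3-methylcyclohex-2-en-1-one; 11 ethenylmagnesium bromide
Product: 13 (3S,4R)-4-[(2S)-1,2-bis(triethylsilyloxy)propan-2-yl]-3-ethenyl-3-methylcyclohexan-1-one, via silyl enol ether 12 (not isolated)
Conditions: 11 (2.5 equiv), CuBr·SMe2 (20 mol%), Me3SiCl, HMPA, THF, −78 °C; then K2CO3, MeOH, 0 °C
Reagents that add atoms: none
Why: copper-catalysed, chlorosilane-accelerated 1,4-addition to the β,β-disubstituted enone should create quaternary C10 with the vinyl group trans to the C5 side chain, because allylic strain with the C10 methyl holds that side chain pseudoaxial and the nucleophile adds axially to the opposite face.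

Step 9
Reactants: 13 (3S,4R)-4-[(2S)-1,2-bis(triethylsilyloxy)propan-2-yl]-3-ethenyl-3-methylcyclohexan-1-one; 14 propan-2-one
Product: 16 (4R,5S)-4-[(2S)-1,2-bis(triethylsilyloxy)propan-2-yl]-5-ethenyl-2-(2-hydroxypropan-2-yl)-5-methylcyclohexan-1-one, via lithium enolate 15 (not isolated)
Conditions: LiN(iPr)2 (1.1 equiv), THF, −78 °C; then 14, −78 °C; aq. NH4Cl
Reagents that add atoms: none
Why: kinetic deprotonation should occur at C7, the α-methylene remote from quaternary C10, and aldol addition of that enolate to acetone installs C11–C13; the new ring stereocentre is removed in step 10 and need not be controlled.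

Step 10
Reactants: 16 (4R,5S)-4-[(2S)-1,2-bis(triethylsilyloxy)propan-2-yl]-5-ethenyl-2-(2-hydroxypropan-2-yl)-5-methylcyclohexan-1-one
Product: 18 (4R,5S)-4-[(2S)-1,2-bis(triethylsilyloxy)propan-2-yl]-5-ethenyl-5-methyl-2-(propan-2-ylidene)cyclohexan-1-one, via tertiary mesylate 17 (not isolated)
Conditions: MeSO2Cl, Et3N, CH2Cl2, 0 °C; then DBU, 25 °C
Reagents that add atoms: none
Why: sulfonylation of the tertiary aldol hydroxyl followed by E1cB elimination should give the conjugated α-isopropylidene ketone, a hindered form of the ring B carbonyl that stays inert through steps 11–13 and carries the allylic hydrogens needed in step 14.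

Step 11
Reactants: 18 (4R,5S)-4-[(2S)-1,2-bis(triethylsilyloxy)propan-2-yl]-5-ethenyl-5-methyl-2-(propan-2-ylidene)cyclohexan-1-one
Product: 19 (2S)-2-[(1R,2S)-2-ethenyl-2-methyl-4-oxo-5-(propan-2-ylidene)cyclohexyl]-2-(triethylsilyloxy)propanal
Conditions: (COCl)2, DMSO, CH2Cl2, −78 → −40 °C; Et3N, −78 → 0 °C
Reagents that add atoms: none
Why: under Swern conditions a primary triethylsilyl ether is cleaved and oxidised directly to the aldehyde while the tertiary silyl ether stays in place, and the aldehyde formed has no α-hydrogen to epimerise.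

Step 12
Reactants: 19 (2S)-2-[(1R,2S)-2-ethenyl-2-methyl-4-oxo-5-(propan-2-ylidene)cyclohexyl]-2-(triethylsilyloxy)propanal
Product: 20 (4S,5R,10R)-4-(triethylsilyloxy)eudesm-7(11)-ene-3,8-dione
Conditions: [Rh(cod)Cl]2 (5 mol%), rac-BINAP (11 mol%), Na[B(3,5-(CF3)2C6H3)4] (10 mol%), ClCH2CH2Cl, 60 °C
Reagents that add atoms: none
Why: Proposed new method: a cationic monovalent rhodium bisphosphine complex is expected to insert into the formyl C–H bond of 19, add the hydride to the C10 vinyl group in the anti-Markovnikov sense (H to C1, Rh to C2) to give a seven-membered acyl(alkyl) trivalent rhodium metallacycle, and reductively eliminate to forge C2–C3 of 20. The closest known reaction types are the rhodium-catalysed intramolecular alkene hydroacylation of pent-4-enals to cyclopentanones and the endo-selective hydroacylation of ortho-allylbenzaldehydes to six-membered ketones; an aliphatic α-siloxy hex-5-enal has not been shown to close this way. Ring A closes in the 6-endo-trig mode (both vinyl carbons end up in the ring), and because the step is an isomerisation it leaves no activating group to be removed. No stereocentre is formed; the trans ring fusion follows from the trans arrangement of the C1–C2 and C4–C3 arms on C10 and C5 fixed in steps 4 and 8, which holds both arms equatorial on ring B within bonding distance. The step needs endo over exo regioselectivity and must outrun decarbonylation: Markovnikov insertion would put rhodium on the neopentyl-type C1 next to quaternary C10, the vinyl group has no allylic hydrogen and cannot isomerise, the aldehyde sits on fully substituted C4 so it cannot enolise and its tertiary acyl group should lose CO slowly, and the silyl ether blocks α-ketol rearrangement.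

Step 13
Reactants: 20 (4S,5R,10R)-4-(triethylsilyloxy)eudesm-7(11)-ene-3,8-dione
Product: 21 (3S,4S,5R,10R)-3-hydroxy-4-(triethylsilyloxy)eudesm-7(11)-en-8-one
Conditions: NaBH4 (1 equiv), MeOH/CH2Cl2, −78 → −40 °C
Reagents that add atoms: none
Why: borohydride should reduce the inductively activated α-siloxy ketone in preference to the conjugated, doubly flanked C8 ketone and add axially from the α-face, anti to the axial C15 methyl, to give the equatorial (3S)-alcohol.

Step 14
Reactants: 21 (3S,4S,5R,10R)-3-hydroxy-4-(triethylsilyloxy)eudesm-7(11)-en-8-one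
Product: 23 (3S,4S,5R,10R)-3,11-dihydroxy-4-(triethylsilyloxy)eudesm-6-en-8-one, via allylic hydroperoxide 22 (not isolated)
Conditions: O2, tetraphenylporphyrin (cat.), visible light, CH2Cl2, −10 °C; then PPh3, 25 °C
Reagents that add atoms: dioxygen, O=O
Why: Schenck ene reaction of singlet oxygen with the s-cis α-isopropylidene ketone follows the known geminal directing effect of the carbonyl group (hydrogen abstraction from C6, oxygen to C11, double bond into conjugation at C6=C7), and the phosphine reduces the hydroperoxide to the tertiary alcohol.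

Step 15
Reactants: 23 (3S,4S,5R,10R)-3,11-dihydroxy-4-(triethylsilyloxy)eudesm-6-en-8-one
Product: 24 (3S,4S,5R,10R)-3,4,11-trihydroxyeudesm-6-en-8-one
Conditions: HF·pyridine, pyridine, THF, 0 → 25 °C
Reagents that add atoms: none
Why: fluoride-assisted cleavage of the tertiary triethylsilyl ether under buffered conditions frees the C4 hydroxyl and removes the bulk next to the C3 hydroxyl before acylation.

Step 16
Reactants: 24 (3S,4S,5R,10R)-3,4,11-trihydroxyeudesm-6-en-8-one; 25 (2Z)-2-methylbut-2-enoic acid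
Product: 27 (3S,4S,5R,10R)-4,11-dihydroxy-8-oxoeudesm-6-en-3-yl (2Z)-2-methylbut-2-enoate, via mixed anhydride 26 (not isolated)
Conditions: 25, 2,4,6-trichlorobenzoyl chloride, Et3N, toluene, 25 °C; then 24, toluene, 75 °C
Reagents that add atoms: none
Why: Yamaguchi esterification through the preformed mixed anhydride should acylate the only secondary hydroxyl (C3) while the tertiary C4 and C11 hydroxyls do not react, and the DMAP-free protocol is chosen because it is known to keep the (Z)-2-methylbut-2-enoyl group from isomerising.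

**Compound list**
1 | hex-5-enal | C=CCCCC=O | starting material
2 | ethyl 2-(triphenyl-λ5-phosphanylidene)propanoate | CCOC(=O)C(C)=P(c1ccccc1)(c1ccccc1)c1ccccc1 | starting material
3 | ethyl (2E)-2-methylocta-2,7-dienoate | C=CCCC/C=C(\C)C(=O)OCC | intermediate
4 | (2E)-2-methylocta-2,7-dien-1-ol | C=CCCC/C=C(\C)CO | intermediate
5 | [(2R,3R)-2-methyl-3-(pent-4-en-1-yl)oxiran-2-yl]methanol | OC[C@@]1(C)O[C@@H]1CCCC=C | intermediate
6 | prop-1-en-2-ylmagnesium bromide | CC(=C)[Mg]Br | starting material
7 | (2S,3R)-2-methyl-3-(prop-1-en-2-yl)oct-7-ene-1,2-diol | CC(=C)[C@@H](CCCC=C)[C@](C)(O)CO | intermediate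
8 | (2S,3R)-2-methyl-3-(prop-1-en-2-yl)-1,2-bis(triethylsilyloxy)oct-7-ene | CC(=C)[C@@H](CCCC=C)[C@](C)(O[Si](CC)(CC)CC)CO[Si](CC)(CC)CC | intermediate
9 | (2S)-2-[(1R)-2-methylcyclohex-2-en-1-yl]-1,2-bis(triethylsilyloxy)propane | CC1=CCCC[C@H]1[C@](C)(O[Si](CC)(CC)CC)CO[Si](CC)(CC)CC | intermediate
10 | (4R)-4-[(2S)-1,2-bis(triethylsilyloxy)propan-2-yl]-3-methylcyclohex-2-en-1-one | CC1=CC(=O)CC[C@H]1[C@](C)(O[Si](CC)(CC)CC)CO[Si](CC)(CC)CC | intermediate
11 | ethenylmagnesium bromide | C=C[Mg]Br | starting material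
12 | (3R,4R)-4-[(2S)-1,2-bis(triethylsilyloxy)propan-2-yl]-3-ethenyl-3-methyl-1-(trimethylsilyloxy)cyclohex-1-ene | C=C[C@]1(C)C=C(O[Si](C)(C)C)CC[C@H]1[C@](C)(O[Si](CC)(CC)CC)CO[Si](CC)(CC)CC | intermediate
13 | (3S,4R)-4-[(2S)-1,2-bis(triethylsilyloxy)propan-2-yl]-3-ethenyl-3-methylcyclohexan-1-one | C=C[C@]1(C)CC(=O)CC[C@H]1[C@](C)(O[Si](CC)(CC)CC)CO[Si](CC)(CC)CC | intermediate
14 | propan-2-one | CC(C)=O | starting material
15 | lithium (4R,5S)-4-[(2S)-1,2-bis(triethylsilyloxy)propan-2-yl]-5-ethenyl-5-methylcyclohex-1-en-1-olate | C=C[C@]1(C)CC(O[Li])=CC[C@H]1[C@](C)(O[Si](CC)(CC)CC)CO[Si](CC)(CC)CC | intermediate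
16 | (4R,5S)-4-[(2S)-1,2-bis(triethylsilyloxy)propan-2-yl]-5-ethenyl-2-(2-hydroxypropan-2-yl)-5-methylcyclohexan-1-one (epimers at ring C2) | C=C[C@]1(C)CC(=O)C(C(C)(C)O)C[C@H]1[C@](C)(O[Si](CC)(CC)CC)CO[Si](CC)(CC)CC | intermediate
17 | 2-[(4R,5S)-4-[(2S)-1,2-bis(triethylsilyloxy)propan-2-yl]-5-ethenyl-5-methyl-2-oxocyclohexyl]propan-2-yl methanesulfonate | C=C[C@]1(C)CC(=O)C(C(C)(C)OS(C)(=O)=O)C[C@H]1[C@](C)(O[Si](CC)(CC)CC)CO[Si](CC)(CC)CC | intermediate
18 | (4R,5S)-4-[(2S)-1,2-bis(triethylsilyloxy)propan-2-yl]-5-ethenyl-5-methyl-2-(propan-2-ylidene)cyclohexan-1-one | C=C[C@]1(C)CC(=O)C(=C(C)C)C[C@H]1[C@](C)(O[Si](CC)(CC)CC)CO[Si](CC)(CC)CC | intermediate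
19 | (2S)-2-[(1R,2S)-2-ethenyl-2-methyl-4-oxo-5-(propan-2-ylidene)cyclohexyl]-2-(triethylsilyloxy)propanal | C=C[C@]1(C)CC(=O)C(=C(C)C)C[C@H]1[C@](C)(O[Si](CC)(CC)CC)C=O | intermediate
20 | (4S,5R,10R)-4-(triethylsilyloxy)eudesm-7(11)-ene-3,8-dione | O=C1CC[C@]2(C)CC(=O)C(=C(C)C)C[C@H]2[C@]1(C)O[Si](CC)(CC)CC | intermediate
21 | (3S,4S,5R,10R)-3-hydroxy-4-(triethylsilyloxy)eudesm-7(11)-en-8-one | O[C@H]1CC[C@]2(C)CC(=O)C(=C(C)C)C[C@H]2[C@]1(C)O[Si](CC)(CC)CC | intermediate
22 | (3S,4S,5R,10R)-11-hydroperoxy-3-hydroxy-4-(triethylsilyloxy)eudesm-6-en-8-one | O[C@H]1CC[C@]2(C)CC(=O)C(C(C)(C)OO)=C[C@H]2[C@]1(C)O[Si](CC)(CC)CC | intermediate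
23 | (3S,4S,5R,10R)-3,11-dihydroxy-4-(triethylsilyloxy)eudesm-6-en-8-one | O[C@H]1CC[C@]2(C)CC(=O)C(C(C)(C)O)=C[C@H]2[C@]1(C)O[Si](CC)(CC)CC | intermediate
24 | (3S,4S,5R,10R)-3,4,11-trihydroxyeudesm-6-en-8-one | O[C@H]1CC[C@]2(C)CC(=O)C(C(C)(C)O)=C[C@H]2[C@]1(C)O | intermediate
25 | (2Z)-2-methylbut-2-enoic acid (angelic acid) | C/C=C(/C)C(=O)O | starting material
26 | (2Z)-2-methylbut-2-enoic 2,4,6-trichlorobenzoic anhydride | C/C=C(/C)C(=O)OC(=O)c1c(Cl)cc(Cl)cc1Cl | intermediate
27 | (3S,4S,5R,10R)-4,11-dihydroxy-8-oxoeudesm-6-en-3-yl (2Z)-2-methylbut-2-enoate | C/C=C(/C)C(=O)O[C@H]1CC[C@]2(C)CC(=O)C(C(C)(C)O)=C[C@H]2[C@]1(C)O | target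

**Totals**
Total step count: 16. Longest linear sequence: 16 steps (from 1 to 27).

**Steps most likely to fail**

Step 12 (the labelled step): the acyl rhodium hydride may lose CO faster than it adds to the hindered vinyl group, insert in the exo sense, or die as a rhodium carbonyl complex. The fallback uses known chemistry and sets out from 18. Hydroboration of the vinyl group with 9-borabicyclo[3.3.1]nonane (THF, 0 °C, where the hindered conjugated ketone is expected to survive) and oxidation with NaBO3·4H2O would give the primary alcohol F1. Appel iodination (I2, PPh3, imidazole) would give the primary iodide F2. Swern oxidation of the primary silyl ether would give the iodo aldehyde F3. SmI2 with catalytic NiI2 in THF at −78 °C would then close ring A by an intramolecular Barbier addition of C2 to C3, giving the carbinol F4 as a mixture of C3 epimers. Dess–Martin oxidation of F4 brings the route back at 20.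

Step 7: hydrogen abstraction may be unselective among C8, C5 and C14, and the primary silyl ether may be lost under the oxidising conditions. The fallback sets out from 9. Epoxidation with mCPBA/NaHCO3 would give the epoxide F5. Opening at the secondary carbon C9 with NaSePh (from (PhSe)2 and NaBH4, EtOH) would give the hydroxy selenide F6. Oxidation with H2O2 and selenoxide elimination away from the carbinol carbon would give the tertiary allylic alcohol F7. Babler–Dauben oxidative transposition with pyridinium chlorochromate, (C5H5NH)[CrO3Cl], returns to 10.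

Step 13: the enone carbonyl may be reduced as well, or the two ketones may not be told apart. The fallback sets out from 20. Luche reduction (NaBH4, CeCl3·7H2O, MeOH, 0 °C) of both carbonyls would give the diol F8. Activated MnO2 in CH2Cl2 would then reoxidise only the allylic C8 alcohol and return to 21.

Further compounds
F1 | step 12 | (4R,5R)-4-[(2S)-1,2-bis(triethylsilyloxy)propan-2-yl]-5-(2-hydroxyethyl)-5-methyl-2-(propan-2-ylidene)cyclohexan-1-one | OCC[C@]1(C)CC(=O)C(=C(C)C)C[C@H]1[C@](C)(O[Si](CC)(CC)CC)CO[Si](CC)(CC)CC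
F2 | step 12 | (4R,5S)-4-[(2S)-1,2-bis(triethylsilyloxy)propan-2-yl]-5-(2-iodoethyl)-5-methyl-2-(propan-2-ylidene)cyclohexan-1-one | ICC[C@]1(C)CC(=O)C(=C(C)C)C[C@H]1[C@](C)(O[Si](CC)(CC)CC)CO[Si](CC)(CC)CC
F3 | step 12 | (2S)-2-[(1R,2S)-2-(2-iodoethyl)-2-methyl-4-oxo-5-(propan-2-ylidene)cyclohexyl]-2-(triethylsilyloxy)propanal | ICC[C@]1(C)CC(=O)C(=C(C)C)C[C@H]1[C@](C)(O[Si](CC)(CC)CC)C=O
F4 | step 12 | (4S,5R,10R)-3-hydroxy-4-(triethylsilyloxy)eudesm-7(11)-en-8-one as a mixture of C3 epimers | OC1CC[C@]2(C)CC(=O)C(=C(C)C)C[C@H]2[C@]1(C)O[Si](CC)(CC)CC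
F5 | step 7 | (2S)-2-[(2R)-1-methyl-7-oxabicyclo[4.1.0]heptan-2-yl]-1,2-bis(triethylsilyloxy)propane as a mixture at the oxirane carbons | CC12OC1CCC[C@H]2[C@](C)(O[Si](CC)(CC)CC)CO[Si](CC)(CC)CC
F6 | step 7 | (2S)-2-[(1R)-2-hydroxy-2-methyl-3-(phenylselanyl)cyclohexyl]-1,2-bis(triethylsilyloxy)propane | CC1(O)C([Se]c2ccccc2)CCC[C@H]1[C@](C)(O[Si](CC)(CC)CC)CO[Si](CC)(CC)CC
F7 | step 7 | (2S)-2-[(1R)-2-hydroxy-2-methylcyclohex-3-en-1-yl]-1,2-bis(triethylsilyloxy)propane | CC1(O)C=CCC[C@H]1[C@](C)(O[Si](CC)(CC)CC)CO[Si](CC)(CC)CC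
F8 | step 13 | (3S,4S,5R,10R)-4-(triethylsilyloxy)eudesm-7(11)-ene-3,8-diol as a mixture of C8 epimers | O[C@H]1CC[C@]2(C)CC(O)C(=C(C)C)C[C@H]2[C@]1(C)O[Si](CC)(CC)CC
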